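The readings stem from a simulated flask for substances that don't exist; noise was put on by code.

The ash flask holds more Z than larch, 20 mM against 13 mM, yet at 40.0 min their Z readings differ by just 0.5 percentage points, near the scatter of 0.3 points. So the readings fit a rate of first order in [Z].

| flask | Z | remark | time |
|---|---|---|---|
| ash | 20 mM | the very flask that is asked about, followed so far |  |
| larch | 13 mM | run made earlier |  |
| flask | 20 mM |  | 2.0 h |

- ash (time / min: Q / %, Z / %): 15.0: 16.6, 68.4; 20.0: 20.3, 61.1; 25.0: 22.5, 54.5; 30.0: 24.7, 49.2; 40.0: 28.3, 40.0
- larch (time / min: Q / %, Z / %): 15.0: 16.1, 69.4; 20.0: 20.0, 62.1; 30.0: 25.4, 50.0; 40.0: 28.0, 40.5; 60.0: 29.4, 27.6; 80.0: 27.5, 18.9; 120: 20.3, 9.1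

(scatter of a reading: 0.3 percentage points)

- the numbers in the tables scatter with a standard deviation of 0.3 percentage points
- a reading or a percentage of Q counts all its forms, free or not
- a reading of Z is of its free form alone

1. time, not beyond 2.0 h, at which the flask holds most Q
2. the amount of Q, in percent of the Z charged, at that time

Larch's Z from 20.0 min to 120 min gives 0.0192 min⁻¹, the fading constant of Z: the natural logarithm of the ratio of two Z readings over the time between them (an apparent first-order rate constant).

Q starts steeply in ash, at about 0.0111 min⁻¹ as a share of the charge up to 15.0 min, and has bent to 0.00360 min⁻¹ by 40.0 min. In larch its top reading, 29.4% at 60.0 min, stands just past the point where Q overtakes Z, which reads 27.6% there. Beyond that point Q falls, to 20.3% by 120 min. The crossing of Q and Z is therefore the mark to watch.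

Carried by the fading constant from 40.0% at 40.0 min down to that top level, ash's Z arrives at 0.934 h, earlier than the limit of 2.0 h. This reckoning therefore expects Q near 29.4% at that time.

The forecast comes by another road, “A parabola through these puts the peak near 58 min at about 29.4–29.6”, and commits to 29.6% at 0.93 h.

The flask gives 29.8% at 0.952 h.

    Z → Q (k = 2.41 × 10⁻⁴ s⁻¹)
    Z → X (k = 1.12 × 10⁻⁴ s⁻¹)
    Q → D (k = 2.78 × 10⁻⁴ s⁻¹)
    Z + Q ⇌ E, settled at all times (K = 34.0 M⁻¹)

At 0.952 h the flask holds Z 28.7% and Q 29.8%, bound forms of Q counted, so the two stand side by side at the peak. The fading constant, carried from the ash reading at 40.0 min, gives Z 28.8% at that time. A neighbouring flask has the same charge and is read later, at 5.0 h. The same reckoning gives it Z 0.272%, and that neighbouring flask holds 0.29% of the charged Z, unbound.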